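**Strategy**

In quinic acid numbering (C1 quaternary, C5 free carbinol), the cyclohexane ring is closed across C3–C4, the adjacent carbinol carbons that carry the two vanilloyl esters. A SmI2 pinacol cyclization of a 1,6-dialdehyde joins these two carbonyl carbons of like polarity and sets the cis-3,4-diol in one operation. It exploits the cis-1,3 relation of the C1 carboxyl and the C5 oxygen: tied as a γ-lactone (a ring absent from the target, from (R)-5-(hydroxymethyl)butyrolactone), they hold the C1 CH2CHO arm and the C5 CHO on one face, so closure gives the bicyclic quinide skeleton with the diol anti to the lactone bridge. Double acylation and acid hydrolysis finish.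

Key step: step 7

Remark: quinic acid numbering (C1 quaternary carbon, C7 carboxyl carbon) is used for the carbocycle atoms in the explanations, also for the lactone intermediates.
Assumption: (R)-5-(hydroxymethyl)dihydrofuran-2(3H)-one (the D-glutamic acid-derived lactone) and 4-acetoxy-3-methoxybenzoic acid (O-acetylvanillic acid) are taken as catalogue compounds.
Remark: step 8 consumes two molecules of acid 13 per molecule of diol 12, one for each hydroxyl; the first stands on the Reactants line and the second on the reagent line of that step.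

**Route**

Step 1
Reactants: 1 (R)-5-(hydroxymethyl)dihydrofuran-2(3H)-one
Product: 2 (R)-5-[(triethylsilyloxy)methyl]dihydrofuran-2(3H)-one
Conditions: Et3SiCl, imidazole, CH2Cl2, 0 °C → rt
Reagents that add atoms: chlorotriethylsilane, CC[Si](Cl)(CC)CC
Why: Imidazole-promoted silylation of the only hydroxyl should be clean and leaves C5 untouched; the triethylsilyl ether is chosen because a primary one can later be oxidised directly to the aldehyde.

Step 2
Reactants: 2 (R)-5-[(triethylsilyloxy)methyl]dihydrofuran-2(3H)-one
Product: 4 (5R)-3-allyl-5-[(triethylsilyloxy)methyl]dihydrofuran-2(3H)-one (mixture of C3 epimers), via lithium enolate 3 (not isolated)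
Conditions: LiN(i-Pr)2, THF, −78 °C; allyl bromide, −78 → −40 °C
Reagents that add atoms: allyl bromide, C=CCBr
Why: Kinetic lactone enolate alkylation with a reactive allylic bromide should give the mono-allyl lactone; the configuration of the new α-carbon (trans expected) does not matter because it is erased by enolisation in step 3.

Step 3
Reactants: 4 (5R)-3-allyl-5-[(triethylsilyloxy)methyl]dihydrofuran-2(3H)-one
Product: 6 (3S,5R)-3-allyl-3-hydroxy-5-[(triethylsilyloxy)methyl]dihydrofuran-2(3H)-one (hydroxyl trans and allyl cis to the C5 side chain), via potassium enolate 5 (not isolated)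
Conditions: KN(SiMe3)2, THF, −78 °C; trans-3-phenyl-2-(phenylsulfonyl)oxaziridine, −78 °C; aq. NH4Cl
Reagents that add atoms: trans-3-phenyl-2-(phenylsulfonyl)oxaziridine, O=S(=O)(c1ccccc1)N1OC1c1ccccc1
Why: Davis oxidation of the tetrasubstituted enolate should deliver oxygen to the face anti to the C5 silyloxymethyl group (1,3-induction, the same sense as second alkylations of such lactones), which sets C1 with the hydroxyl trans and the allyl arm cis to the C5 side chain as the ring closure requires.

Step 4
Reactants: 6 (3S,5R)-3-allyl-3-hydroxy-5-[(triethylsilyloxy)methyl]dihydrofuran-2(3H)-one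
Product: 7 (3S,5R)-3-allyl-3-(triethylsilyloxy)-5-[(triethylsilyloxy)methyl]dihydrofuran-2(3H)-one
Conditions: Et3SiOTf, 2,6-lutidine, CH2Cl2, −78 → 0 °C
Reagents that add atoms: triethylsilyl trifluoromethanesulfonate, CC[Si](CC)(CC)OS(=O)(=O)C(F)(F)F
Why: Silyl triflate with a hindered base silylates even a tertiary α-hydroxy lactone; the ether blocks O1 against acylation in step 8 and keeps the later diol extractable.

Step 5
Reactants: 7 (3S,5R)-3-allyl-3-(triethylsilyloxy)-5-[(triethylsilyloxy)methyl]dihydrofuran-2(3H)-one
Product: 9 (2R,4S)-4-allyl-5-oxo-4-(triethylsilyloxy)tetrahydrofuran-2-carbaldehyde, via alkoxysulfonium chloride 8 (not isolated)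
Conditions: (COCl)2, DMSO, CH2Cl2, −78 → −40 °C; i-Pr2NEt, −78 → 0 °C
Reagents that add atoms: none
Why: Under Swern conditions a primary triethylsilyl ether is cleaved and oxidised in one operation (oxidative desilylation) while the tertiary silyl ether and the alkene should survive; running it before the ozonolysis keeps amine base away from the β-silyloxy aldehyde made in step 6.

Step 6
Reactants: 9 (2R,4S)-4-allyl-5-oxo-4-(triethylsilyloxy)tetrahydrofuran-2-carbaldehyde
Product: 11 (2R,4R)-5-oxo-4-(2-oxoethyl)-4-(triethylsilyloxy)tetrahydrofuran-2-carbaldehyde, via ozonide 10 (not isolated)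
Conditions: O3, CH2Cl2, −78 °C; PPh3, −78 °C → rt; crude product used at once
Reagents that add atoms: ozone, [O-][O+]=O
Why: Ozonolysis with reductive work-up cleaves the terminal alkene to the C3 aldehyde under neutral conditions that the elimination-prone β-silyloxy aldehyde and the α-oxygenated aldehyde should tolerate.

Step 7
Reactants: 11 (2R,4R)-5-oxo-4-(2-oxoethyl)-4-(triethylsilyloxy)tetrahydrofuran-2-carbaldehyde
Product: 12 1-O-triethylsilylquinide, (1S,3R,4R,5R)-3,4-dihydroxy-1-(triethylsilyloxy)-6-oxabicyclo[3.2.1]octan-7-one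
Conditions: SmI2 (0.1 M in THF, about 3 equiv), t-BuOH, THF, −78 → −20 °C, slow addition of 11 at high dilution; aq. NH4Cl
Reagents that add atoms: none
Why: Two single-electron transfers from divalent samarium turn both aldehydes into ketyl radical anions that are held on trivalent samarium and combine at carbon, so the two electrophilic carbonyl carbons C3 and C4 are joined reductively. The closest known reaction type is the SmI2-mediated intramolecular pinacol cyclization of oxygenated 1,6-dialdehydes, which gives cis-cyclohexane-1,2-diols. The carbocycle closes as a six-membered ring (formally 6-exo addition of the C3 ketyl to the C4 carbonyl) across the cis-disubstituted γ-lactone, giving the 6-oxabicyclo[3.2.1]octan-7-one skeleton with the lactone bridge diaxial on the new chair. C3 and C4 are set together: the cis relation comes from the samarium chelate of the two oxygens, and the face comes from the lactone, because the C3 oxygen must be equatorial (the axial position points into the bridge) and the C4 oxygen then sits axial and anti to the C5–O bond, the usual anti relation to an α-oxygen. The step needs cis over trans selectivity and carbonyl coupling in preference to reductive loss of the C5 oxygen or aldol side reactions; low temperature, high dilution, the absence of HMPA and the rigid tether should secure this. A dialdehyde epimerised at C5 cannot bridge the lactone and is left behind, so the diol should emerge as a single enantiomer.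

Step 8
Reactants: 12 1-O-triethylsilylquinide; 13 4-acetoxy-3-methoxybenzoic acid
Product: 15 3,4-bis-O-(4-acetoxy-3-methoxybenzoyl)-1-O-triethylsilylquinide, via 4-acetoxy-3-methoxybenzoyl chloride 14 (not isolated)
Conditions: 13 (2.6 equiv), (COCl)2 (3 equiv), cat. DMF, CH2Cl2, 0 °C → rt, evaporate; then 12 (1 equiv), pyridine, DMAP, CH2Cl2, 0 °C → rt
Reagents that add atoms: 4-acetoxy-3-methoxybenzoic acid (second equivalent of 13, likewise used as chloride 14), COc1cc(C(=O)O)ccc1OC(C)=O
Why: Acid chloride acylation with pyridine and nucleophilic catalysis by DMAP should esterify both secondary hydroxyls, the equatorial O3 first and the axial O4 under the excess of chloride, so that two molecules of 14 are taken up per molecule of 12; both positions need the same acyl group and the tertiary oxygen is blocked, so no differentiation is required.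

Step 9
Reactants: 15 3,4-bis-O-(4-acetoxy-3-methoxybenzoyl)-1-O-triethylsilylquinide
Product: 16 Burkinabin A, 3,4-di-O-vanilloylquinic acid, (1R,3R,4S,5R)-1,5-dihydroxy-3,4-bis[(4-hydroxy-3-methoxybenzoyl)oxy]cyclohexane-1-carboxylic acid
Conditions: 2 M aq. HCl/THF (1:3), rt → 40 °C, monitored; lyophilisation and reversed-phase purification
Reagents that add atoms: water, O
Why: Acid-catalysed hydrolysis should cleave the tertiary silyl ether and the two phenolic acetates and open the strained bridged γ-lactone by acyl–oxygen cleavage (C5 keeps its oxygen and configuration), while the secondary vanilloyl esters hydrolyse far more slowly and acyl migration is suppressed at low pH.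

**Compound list**

1 | (R)-5-(hydroxymethyl)dihydrofuran-2(3H)-one | OC[C@H]1CCC(=O)O1 | starting material
2 | (R)-5-[(triethylsilyloxy)methyl]dihydrofuran-2(3H)-one | CC[Si](CC)(CC)OC[C@H]1CCC(=O)O1 | intermediate
3 | lithium enolate of 2 | CC[Si](CC)(CC)OC[C@H]1CC=C([O-])O1.[Li+] | intermediate
4 | (5R)-3-allyl-5-[(triethylsilyloxy)methyl]dihydrofuran-2(3H)-one (mixture of C3 epimers) | CC[Si](CC)(CC)OC[C@H]1CC(CC=C)C(=O)O1 | intermediate
5 | potassium enolate of 4 | CC[Si](CC)(CC)OC[C@H]1CC(CC=C)=C([O-])O1.[K+] | intermediate
6 | (3S,5R)-3-allyl-3-hydroxy-5-[(triethylsilyloxy)methyl]dihydrofuran-2(3H)-one | CC[Si](CC)(CC)OC[C@H]1C[C@@](O)(CC=C)C(=O)O1 | intermediate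
7 | (3S,5R)-3-allyl-3-(triethylsilyloxy)-5-[(triethylsilyloxy)methyl]dihydrofuran-2(3H)-one | CC[Si](CC)(CC)OC[C@H]1C[C@@](O[Si](CC)(CC)CC)(CC=C)C(=O)O1 | intermediate
8 | alkoxydimethylsulfonium chloride formed at the primary oxygen of 7 | C[S+](C)OC[C@H]1C[C@@](O[Si](CC)(CC)CC)(CC=C)C(=O)O1.[Cl-] | intermediate
9 | (2R,4S)-4-allyl-5-oxo-4-(triethylsilyloxy)tetrahydrofuran-2-carbaldehyde | O=C[C@H]1C[C@@](O[Si](CC)(CC)CC)(CC=C)C(=O)O1 | intermediate
10 | secondary ozonide (1,2,4-trioxolane) of 9 | O=C[C@H]1C[C@@](O[Si](CC)(CC)CC)(CC2OCOO2)C(=O)O1 | intermediate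
11 | (2R,4R)-5-oxo-4-(2-oxoethyl)-4-(triethylsilyloxy)tetrahydrofuran-2-carbaldehyde | O=C[C@H]1C[C@@](O[Si](CC)(CC)CC)(CC=O)C(=O)O1 | intermediate
12 | 1-O-triethylsilylquinide, (1S,3R,4R,5R)-3,4-dihydroxy-1-(triethylsilyloxy)-6-oxabicyclo[3.2.1]octan-7-one | O[C@H]1[C@H]2C[C@](O[Si](CC)(CC)CC)(C(=O)O2)C[C@H]1O | intermediate
13 | 4-acetoxy-3-methoxybenzoic acid | COc1cc(C(=O)O)ccc1OC(C)=O | starting material
14 | 4-acetoxy-3-methoxybenzoyl chloride | COc1cc(C(=O)Cl)ccc1OC(C)=O | intermediate
15 | 3,4-bis-O-(4-acetoxy-3-methoxybenzoyl)-1-O-triethylsilylquinide (configuration of 12; both acyloxy groups anti to the lactone bridge) | COc1cc(C(=O)O[C@H]2[C@H]3C[C@](O[Si](CC)(CC)CC)(C(=O)O3)C[C@H]2OC(=O)c2ccc(OC(C)=O)c(OC)c2)ccc1OC(C)=O | intermediate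
16 | Burkinabin A, 3,4-di-O-vanilloylquinic acid | COc1cc(C(=O)O[C@H]2[C@H](O)C[C@](O)(C(=O)O)C[C@H]2OC(=O)c2ccc(O)c(OC)c2)ccc1O | target

**Count**

Total steps: 9. Longest linear sequence: 9 steps (1 to 16).

**Steps most likely to fail**

Step 7. The C4 ketyl may expel the C5 oxygen (reductive β-elimination that opens the lactone), one aldehyde may simply be reduced before coupling, or cis control may leak to the trans-diol. The fallback makes the same bond as an alkene. Setting out from aldehyde 9, Wittig methylenation (Ph3PCH3Br, KN(SiMe3)2, THF, −78 → 0 °C) would give (3S,5R)-3-allyl-3-(triethylsilyloxy)-5-vinyldihydrofuran-2(3H)-one F1. Ring-closing metathesis (second-generation Grubbs catalyst, CH2Cl2, 40 °C, high dilution) would give the bridged alkene (1S,5R)-1-(triethylsilyloxy)-6-oxabicyclo[3.2.1]oct-3-en-7-one F2. Dihydroxylation (cat. OsO4, NMO, acetone/water) from the open face anti to the lactone bridge would give diol 12, where the route is rejoined.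

Step 3. The small silyloxymethyl group may shield its enolate face too weakly, so that oxygen is delivered to both faces, and the enolate may add to the sulfonimine by-product. The fallback changes the control element to a trityloxymethyl shield. Setting out from 1, tritylation (Ph3CCl, pyridine) would give (R)-5-(trityloxymethyl)dihydrofuran-2(3H)-one F3. Allylation (LiN(i-Pr)2, allyl bromide, THF, −78 °C) would give (5R)-3-allyl-5-(trityloxymethyl)dihydrofuran-2(3H)-one F4. Enolate hydroxylation as in step 3 would give (3S,5R)-3-allyl-3-hydroxy-5-(trityloxymethyl)dihydrofuran-2(3H)-one F5. Detritylation (HCO2H, Et2O, rt) would give (3S,5R)-3-allyl-3-hydroxy-5-(hydroxymethyl)dihydrofuran-2(3H)-one F6. Double silylation (Et3SiOTf, 2,6-lutidine, CH2Cl2) would return to 7.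

Step 5. The HCl generated may also remove the tertiary silyl ether, the primary ether may be cleaved incompletely, or the carbon α to the new aldehyde may epimerise when base is added. The fallback separates deprotection from oxidation. Setting out from 7, selective solvolysis of the primary silyl ether (PPTS, MeOH/CH2Cl2, 0 °C) would give (3S,5R)-3-allyl-5-(hydroxymethyl)-3-(triethylsilyloxy)dihydrofuran-2(3H)-one F7. Buffered Dess–Martin oxidation (Dess–Martin periodinane, NaHCO3, CH2Cl2, 0 °C) would return to 9.

**Further compounds**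

F1 | step 7 | (3S,5R)-3-allyl-3-(triethylsilyloxy)-5-vinyldihydrofuran-2(3H)-one | C=C[C@H]1C[C@@](O[Si](CC)(CC)CC)(CC=C)C(=O)O1
F2 | step 7 | (1S,5R)-1-(triethylsilyloxy)-6-oxabicyclo[3.2.1]oct-3-en-7-one | C1=CC[C@]2(O[Si](CC)(CC)CC)C[C@H]1OC2=O
F3 | step 3 | (R)-5-(trityloxymethyl)dihydrofuran-2(3H)-one | C(OC[C@H]1CCC(=O)O1)(c1ccccc1)(c1ccccc1)c1ccccc1
F4 | step 3 | (5R)-3-allyl-5-(trityloxymethyl)dihydrofuran-2(3H)-one (mixture of C3 epimers) | C(OC[C@H]1CC(CC=C)C(=O)O1)(c1ccccc1)(c1ccccc1)c1ccccc1
F5 | step 3 | (3S,5R)-3-allyl-3-hydroxy-5-(trityloxymethyl)dihydrofuran-2(3H)-one | C(OC[C@H]1C[C@@](O)(CC=C)C(=O)O1)(c1ccccc1)(c1ccccc1)c1ccccc1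
F6 | step 3 | (3S,5R)-3-allyl-3-hydroxy-5-(hydroxymethyl)dihydrofuran-2(3H)-one | OC[C@H]1C[C@@](O)(CC=C)C(=O)O1
F7 | step 5 | (3S,5R)-3-allyl-5-(hydroxymethyl)-3-(triethylsilyloxy)dihydrofuran-2(3H)-one | OC[C@H]1C[C@@](O[Si](CC)(CC)CC)(CC=C)C(=O)O1
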